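**Retrosynthetic overview**
- The target is a (2S)-flavan: a chroman with ring A carrying 5,7-hydroxyls and, at C8, a 2-(4-hydroxyphenyl)-1,2-dioxoethyl group. The diketone is traced back to a diarylalkyne (oxidation), the alkyne to a C8 bromide and an aryl acetylene (Sonogashira), and the bromide to the parent 5,7-dioxygenated chroman.
- The strategy rests on the pyran ring: O1 and the C4 methylene sit on adjacent ring A carbons (C8a and C4a), and the 4-oxyphenyl group sits on C2. Cutting O1–C2 and C3–C4 in a retro-[4+2] sense gives a ring A ortho-quinone methide and a 4-oxystyrene.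
- The methide is generated from a salicyl alcohol in which only the oxygen destined to become O1 is free (from 2,4,6-trihydroxybenzaldehyde); the styrene comes from 4-hydroxybenzaldehyde.
- Ring order: ring A and both 4-oxyphenyl rings are bought; the pyran ring is the only ring formed, in the enantioselective cycloaddition, which also sets the single stereocentre C2.

Key step: step 5

Assumption: the sense of induction of the chiral acid in step 5 cannot be predicted with confidence; the enantiomer to be used is the one that favours the (2S)-chroman.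

**Route**

Step 1
Reactants: 1 2,4,6-trihydroxybenzaldehyde
Product: 2 2-hydroxy-4,6-bis(methoxymethoxy)benzaldehyde
Conditions: MOMCl (2.1 equiv), i-Pr2NEt, CH2Cl2, 0 °C to rt
Reagents that add atoms: chloromethyl methyl ether, COCCl
Why: Phenol O-alkylation (MOM protection) should stop at the bis-ether, because the 4-hydroxyl and one of the two equivalent ortho hydroxyls react while the last ortho hydroxyl is held in a hydrogen bond to the aldehyde.

Step 2
Reactants: 2 2-hydroxy-4,6-bis(methoxymethoxy)benzaldehyde
Product: 3 2-(hydroxymethyl)-3,5-bis(methoxymethoxy)phenol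
Conditions: NaBH4, THF/MeOH, 0 °C; pH 7 buffer work-up, used without chromatography
Reagents that add atoms: none
Why: Hydride reduction of the aldehyde under basic conditions leaves the MOM acetals intact, and a neutral work-up avoids premature ionisation of the very electron-rich benzylic alcohol.

Step 3
Reactants: 4 4-hydroxybenzaldehyde
Product: 5 4-(methoxymethoxy)benzaldehyde
Conditions: MOMCl, i-Pr2NEt, CH2Cl2, 0 °C to rt
Reagents that add atoms: chloromethyl methyl ether, COCCl
Why: Routine MOM protection of a phenol by O-alkylation.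

Step 4
Reactants: 5 4-(methoxymethoxy)benzaldehyde
Product: 6 1-ethenyl-4-(methoxymethoxy)benzene
Conditions: Ph3PCH3Br, KOt-Bu, THF, 0 °C to rt
Reagents that add atoms: methyltriphenylphosphonium bromide, C[P+](c1ccccc1)(c1ccccc1)c1ccccc1.[Br-]
Why: Wittig methylenation of an aromatic aldehyde with the unstabilised ylide should give the terminal alkene, the acetal being inert to base.

Step 5
Reactants: 3 2-(hydroxymethyl)-3,5-bis(methoxymethoxy)phenol; 6 1-ethenyl-4-(methoxymethoxy)benzene
Product: 8 (2S)-5,7-bis(methoxymethoxy)-2-[4-(methoxymethoxy)phenyl]chromane, via ortho-quinone methide 7 (not isolated)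
Conditions: 3,3'-bis(2,4,6-triisopropylphenyl)-1,1'-binaphthyl-2,2'-diyl hydrogen phosphate (10 mol%, with the enantiomer chosen to give the (2S)-chroman 8), 5 Å MS, PhCF3, 0 °C to rt; 3 added slowly to 6 (4 equiv)
Reagents that add atoms: none
Why: Proposed new method: the chiral phosphoric acid protonates the benzylic hydroxyl of 3, whose ionisation is driven by the ortho and para oxygen substituents, and the resulting ortho-quinone methide 7 stays hydrogen-bonded to the phosphate through its carbonyl oxygen while the electron-rich styrene 6 adds in an inverse-electron-demand hetero-Diels–Alder reaction, the methide CH2 bonding to the styrene terminus (C3–C4) and the oxygen to the benzylic carbon (O1–C2). The closest known reaction type is the chiral Brønsted acid catalysed [4+2] cycloaddition of in situ ortho-quinone methides bearing an aryl group on the methide carbon with styrenes, together with the racemic thermal cycloaddition of unsubstituted ortho-quinone methides with styrenes; the new element is enantiocontrol with a bare CH2 terminus. The pyran ring closes by this intermolecular [4+2] cycloaddition with rearomatisation of ring A, probably asynchronously with C–C bonding ahead of C–O bonding. The single stereocentre C2 is set by the catalyst: the phosphate bridges the methide oxygen and the developing 4-alkoxybenzylic cation, so that one face of the styrene benzylic carbon is presented to oxygen, and the (2S) sense is fixed by the choice of catalyst enantiomer. Regioselectivity follows from the polarity of both partners and from the fact that only one ring A oxygen is free, while selectivity over Friedel–Crafts oligomerisation of 7 with electron-rich arenes is sought by keeping 7 dilute (slow addition) in an excess of 6 over molecular sieves.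

Step 6
Reactants: 8 (2S)-5,7-bis(methoxymethoxy)-2-[4-(methoxymethoxy)phenyl]chromane
Product: 9 (2S)-8-bromo-5,7-bis(methoxymethoxy)-2-[4-(methoxymethoxy)phenyl]chromane
Conditions: NBS (1.0 equiv), CH2Cl2, −78 °C to −20 °C, dark
Reagents that add atoms: N-bromosuccinimide, O=C1CCC(=O)N1Br
Why: Electrophilic aromatic bromination should occur on the phloroglucinol-type ring A rather than the mono-oxygenated ring B, and at C8 (next to the tied-back ring oxygen) rather than at C6 (between two MOM ethers), in line with the C8-selective bromination of protected 5,7-dioxygenated flavans; C2 is not touched.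

Step 7
Reactants: 10 4-ethynylphenol
Product: 11 1-ethynyl-4-(methoxymethoxy)benzene
Conditions: MOMCl, i-Pr2NEt, CH2Cl2, 0 °C
Reagents that add atoms: chloromethyl methyl ether, COCCl
Why: MOM protection of the phenol by O-alkylation under mild base leaves the terminal alkyne untouched.

Step 8
Reactants: 9 (2S)-8-bromo-5,7-bis(methoxymethoxy)-2-[4-(methoxymethoxy)phenyl]chromane; 11 1-ethynyl-4-(methoxymethoxy)benzene
Product: 12 (2S)-5,7-bis(methoxymethoxy)-2-[4-(methoxymethoxy)phenyl]-8-{[4-(methoxymethoxy)phenyl]ethynyl}chromane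
Conditions: PdCl2(MeCN)2 (3 mol%), 2-dicyclohexylphosphino-2',4',6'-triisopropylbiphenyl (XPhos, 9 mol%), Cs2CO3, MeCN, 80 °C
Reagents that add atoms: none
Why: Copper-free Sonogashira coupling, in which the bulky electron-rich biarylphosphine allows oxidative addition into the hindered, electron-rich aryl bromide and the carbonate base spares the acetals and the C2 stereocentre.

Step 9
Reactants: 12 (2S)-5,7-bis(methoxymethoxy)-2-[4-(methoxymethoxy)phenyl]-8-{[4-(methoxymethoxy)phenyl]ethynyl}chromane
Product: 13 1-[(2S)-5,7-bis(methoxymethoxy)-2-[4-(methoxymethoxy)phenyl]chroman-8-yl]-2-[4-(methoxymethoxy)phenyl]ethane-1,2-dione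
Conditions: PdCl2 (10 mol%), DMSO, 120–140 °C
Reagents that add atoms: dimethyl sulfoxide, CS(C)=O
Why: Palladium dichloride catalysed oxidation of a diarylalkyne to the benzil with DMSO as oxygen donor and terminal oxidant, run neutral and aprotic so that the MOM ethers and the C2 benzylic ether should survive.

Step 10
Reactants: 13 1-[(2S)-5,7-bis(methoxymethoxy)-2-[4-(methoxymethoxy)phenyl]chroman-8-yl]-2-[4-(methoxymethoxy)phenyl]ethane-1,2-dione
Product: 14 1-[(2S)-5,7-dihydroxy-2-(4-hydroxyphenyl)chroman-8-yl]-2-(4-hydroxyphenyl)ethane-1,2-dione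
Conditions: HCl (3 M aq.), MeOH/THF, 40 °C
Reagents that add atoms: none
Why: Acid-catalysed transacetalisation to methanol removes all four MOM groups, and the mild temperature together with the C8 acyl group, which lowers the basicity of O1, should keep the C2–O1 benzylic ether from ionising, so the (2S) centre is retained.

**Compound list**

1 | 2,4,6-trihydroxybenzaldehyde | O=Cc1c(O)cc(O)cc1O | starting material
2 | 2-hydroxy-4,6-bis(methoxymethoxy)benzaldehyde | O=Cc1c(O)cc(OCOC)cc1OCOC | intermediate
3 | 2-(hydroxymethyl)-3,5-bis(methoxymethoxy)phenol | OCc1c(O)cc(OCOC)cc1OCOC | intermediate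
4 | 4-hydroxybenzaldehyde | O=Cc1ccc(O)cc1 | starting material
5 | 4-(methoxymethoxy)benzaldehyde | COCOc1ccc(C=O)cc1 | intermediate
6 | 1-ethenyl-4-(methoxymethoxy)benzene | COCOc1ccc(C=C)cc1 | intermediate
7 | 3,5-bis(methoxymethoxy)-6-methylidenecyclohexa-2,4-dien-1-one (ortho-quinone methide, not isolated) | C=C1C(=O)C=C(OCOC)C=C1OCOC | intermediate
8 | (2S)-5,7-bis(methoxymethoxy)-2-[4-(methoxymethoxy)phenyl]chromane | COCOc1cc(OCOC)c2c(c1)O[C@H](c1ccc(OCOC)cc1)CC2 | intermediate
9 | (2S)-8-bromo-5,7-bis(methoxymethoxy)-2-[4-(methoxymethoxy)phenyl]chromane | COCOc1cc(OCOC)c2c(c1Br)O[C@H](c1ccc(OCOC)cc1)CC2 | intermediate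
10 | 4-ethynylphenol | C#Cc1ccc(O)cc1 | starting material
11 | 1-ethynyl-4-(methoxymethoxy)benzene | C#Cc1ccc(OCOC)cc1 | intermediate
12 | (2S)-5,7-bis(methoxymethoxy)-2-[4-(methoxymethoxy)phenyl]-8-{[4-(methoxymethoxy)phenyl]ethynyl}chromane | COCOc1cc(OCOC)c2c(c1C#Cc1ccc(OCOC)cc1)O[C@H](c1ccc(OCOC)cc1)CC2 | intermediate
13 | 1-[(2S)-5,7-bis(methoxymethoxy)-2-[4-(methoxymethoxy)phenyl]chroman-8-yl]-2-[4-(methoxymethoxy)phenyl]ethane-1,2-dione | COCOc1cc(OCOC)c2c(c1C(=O)C(=O)c1ccc(OCOC)cc1)O[C@H](c1ccc(OCOC)cc1)CC2 | intermediate
14 | 1-[(2S)-5,7-dihydroxy-2-(4-hydroxyphenyl)chroman-8-yl]-2-(4-hydroxyphenyl)ethane-1,2-dione | O=C(C(=O)c1c(O)cc(O)c2c1O[C@H](c1ccc(O)cc1)CC2)c1ccc(O)cc1 | target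

**Step count**

Total steps: 10. Longest linear sequence: 7 (steps 1, 2, 5, 6, 8, 9, 10; the branch through steps 3, 4 is equally long).

**Steps most likely to fail**

1. Step 5 (proposed new method). Three processes threaten it:
   - poor facial selectivity, because the methide terminus is an unsubstituted CH2 and the styrene offers the catalyst no second binding point;
   - consumption of the methide by Friedel–Crafts alkylation of electron-rich arenes (oligomerisation);
   - acid-induced loss of MOM groups.

   The fallback uses known chemistry and sets out from 2. 1-(4-Hydroxyphenyl)ethanone is MOM-protected (MOMCl, i-Pr2NEt, CH2Cl2) to 1-[4-(methoxymethoxy)phenyl]ethan-1-one F1. Claisen–Schmidt condensation of 2 with F1 (KOH, EtOH, rt) should give (E)-3-[2-hydroxy-4,6-bis(methoxymethoxy)phenyl]-1-[4-(methoxymethoxy)phenyl]prop-2-en-1-one F2. Hydrogenation of the alkene (H2, Pd/C, EtOAc) should give 3-[2-hydroxy-4,6-bis(methoxymethoxy)phenyl]-1-[4-(methoxymethoxy)phenyl]propan-1-one F3. Corey–Bakshi–Shibata reduction ((S)-1-methyl-3,3-diphenyltetrahydro-1H,3H-pyrrolo[1,2-c][1,3,2]oxazaborole, BH3·SMe2 in excess, THF) should give (1R)-3-[2-hydroxy-4,6-bis(methoxymethoxy)phenyl]-1-[4-(methoxymethoxy)phenyl]propan-1-ol F4. Mitsunobu cyclisation (PPh3, diisopropyl azodicarboxylate, THF, 0 °C) then closes the pyran ring by phenol attack with inversion at the carbinol carbon, and the route is rejoined at 8.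

2. Step 9. The MOM ether ortho to the alkyne may be lost or may migrate under the Lewis acidic divalent palladium, followed by 5-endo cyclisation of that oxygen onto the activated alkyne (benzofuran formation); the doubly ortho-substituted alkyne may also oxidise sluggishly.

   The fallback sets out from 12 and avoids π-acid activation. Hydroboration with dicyclohexylborane (THF, 0 °C to rt) and oxidation (NaOH, H2O2) should give a mixture of two regioisomeric deoxybenzoins, which need not be separated: 1-[(2S)-5,7-bis(methoxymethoxy)-2-[4-(methoxymethoxy)phenyl]chroman-8-yl]-2-[4-(methoxymethoxy)phenyl]ethan-1-one F5 and 2-[(2S)-5,7-bis(methoxymethoxy)-2-[4-(methoxymethoxy)phenyl]chroman-8-yl]-1-[4-(methoxymethoxy)phenyl]ethan-1-one F6. Base-mediated aerobic α-oxidation of the mixture (DABCO, air, DMF, 90 °C) should convert both into the same diketone, and the route is rejoined at 13.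

3. Step 8. Oxidative addition into the C8–Br bond, flanked by two oxygen substituents on a very electron-rich ring, may be slow, so that oligomerisation of the alkyne or protodebromination takes over.

   The fallback sets out from 9 and reverses the roles of the coupling partners. Bromine–lithium exchange (n-BuLi, THF, −78 °C) and quenching with DMF should give (2S)-5,7-bis(methoxymethoxy)-2-[4-(methoxymethoxy)phenyl]chromane-8-carbaldehyde F7. Ohira–Bestmann homologation (dimethyl (1-diazo-2-oxopropyl)phosphonate, K2CO3, MeOH, rt) should give (2S)-8-ethynyl-5,7-bis(methoxymethoxy)-2-[4-(methoxymethoxy)phenyl]chromane F8. Classical Sonogashira coupling of F8 with 1-iodo-4-(methoxymethoxy)benzene F9 (made from 4-iodophenol with MOMCl and i-Pr2NEt) under Pd(PPh3)2Cl2, CuI, Et3N, THF at rt puts the oxidative addition on an unhindered aryl iodide, and the route is rejoined at 12.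

**Further compounds**

F1 | step 5 | 1-[4-(methoxymethoxy)phenyl]ethan-1-one | CC(=O)c1ccc(OCOC)cc1
F2 | step 5 | (E)-3-[2-hydroxy-4,6-bis(methoxymethoxy)phenyl]-1-[4-(methoxymethoxy)phenyl]prop-2-en-1-one | COCOc1ccc(cc1)C(=O)/C=C/c1c(O)cc(OCOC)cc1OCOC
F3 | step 5 | 3-[2-hydroxy-4,6-bis(methoxymethoxy)phenyl]-1-[4-(methoxymethoxy)phenyl]propan-1-one | COCOc1ccc(cc1)C(=O)CCc1c(O)cc(OCOC)cc1OCOC
F4 | step 5 | (1R)-3-[2-hydroxy-4,6-bis(methoxymethoxy)phenyl]-1-[4-(methoxymethoxy)phenyl]propan-1-ol | O[C@@H](c1ccc(OCOC)cc1)CCc1c(O)cc(OCOC)cc1OCOC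
F5 | step 9 | 1-[(2S)-5,7-bis(methoxymethoxy)-2-[4-(methoxymethoxy)phenyl]chroman-8-yl]-2-[4-(methoxymethoxy)phenyl]ethan-1-one | COCOc1cc(OCOC)c2c(c1C(=O)Cc1ccc(OCOC)cc1)O[C@H](c1ccc(OCOC)cc1)CC2
F6 | step 9 | 2-[(2S)-5,7-bis(methoxymethoxy)-2-[4-(methoxymethoxy)phenyl]chroman-8-yl]-1-[4-(methoxymethoxy)phenyl]ethan-1-one | COCOc1cc(OCOC)c2c(c1CC(=O)c1ccc(OCOC)cc1)O[C@H](c1ccc(OCOC)cc1)CC2
F7 | step 8 | (2S)-5,7-bis(methoxymethoxy)-2-[4-(methoxymethoxy)phenyl]chromane-8-carbaldehyde | COCOc1cc(OCOC)c2c(c1C=O)O[C@H](c1ccc(OCOC)cc1)CC2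
F8 | step 8 | (2S)-8-ethynyl-5,7-bis(methoxymethoxy)-2-[4-(methoxymethoxy)phenyl]chromane | COCOc1cc(OCOC)c2c(c1C#C)O[C@H](c1ccc(OCOC)cc1)CC2
F9 | step 8 | 1-iodo-4-(methoxymethoxy)benzene | COCOc1ccc(I)cc1
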